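The route rests on recognising that flavone C2 and C3, which belong to both the pyranone and the dihydrooxepine ring, are a masked aryl ketone and the central carbon of a 1,3-diketone. The seven-membered ring (O–C2''–C1''–C3–C2–C1'–C2') is therefore not cyclised but grown from an enantioenriched (S)-2-isopropenylchroman-4-one: a Lewis-acid-promoted homologation with an A-ring α-diazo ketone inserts C3, already carrying the A-ring acyl group, between the ketone carbon and its α-methylene. The ring-expanded β-diketone collapses to the flavone on acid treatment; cobalt-mediated peroxidation of the isopropenyl group, C6 iodination and Suzuki alkenylation complete the synthesis.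

Key step: step 5

Remark (assumptions): flavone numbering is used for the tetracycles, with C1'' = CH2 on C3, C2'' = the stereogenic CH on the 2'-oxygen and C3'' = the carbon on C2''. The sense of induction in step 2 is taken to be adjustable by the choice of ligand enantiomer. The (E)-alkenylboronate 18 is made rather than assumed to be purchasable.

Step 1
Reactants: 1 7-hydroxy-4H-chromen-4-one
Product: 2 4-oxo-4H-chromen-7-yl pivalate
Conditions: PivCl, Et3N, DMAP (cat.), CH2Cl2, 0 °C → rt
Reagents that add atoms: pivaloyl chloride, CC(C)(C)C(=O)Cl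
Why: DMAP-catalysed O-acylation of the only hydroxyl; the pivalate keeps the future B ring electron-poor (more electrophilic C4=O and lower aryl migratory aptitude in step 5, no B-ring iodination in step 9) and is removed later by mild methanolysis.

Step 2
Reactants: 2 4-oxo-4H-chromen-7-yl pivalate; 3 isopropenylboronic acid pinacol ester
Product: 4 (2S)-4-oxo-2-(prop-1-en-2-yl)chroman-7-yl pivalate
Conditions: [RhCl(C2H4)2]2 (3 mol%), (S,S)-Ph-bod* or its antipode (6.6 mol%), K3PO4 (0.3 equiv), dioxane/H2O 10:1, 40 °C
Reagents that add atoms: none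
Why: Rhodium-catalysed asymmetric 1,4-addition of an alkenylboron reagent to the chromone enone (Hayashi–Miyaura reaction), in which the C2-symmetric diene ligand differentiates the enone faces at the alkenyl-rhodium insertion and its enantiomer is chosen so that C2 is formed (S), the weakly basic medium limiting retro-oxa-Michael racemisation.

Step 3
Reactants: 5 1-(2,6-dihydroxy-4-methoxyphenyl)ethan-1-one
Product: 6 1-[4-methoxy-2,6-bis(methoxymethoxy)phenyl]ethan-1-one
Conditions: NaH (2.5 equiv), MOMCl (2.5 equiv), DMF, 0 °C → rt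
Reagents that add atoms: chloromethyl methyl ether, COCCl
Why: Double Williamson etherification of both chelated phenols, which keeps the A-ring fragment symmetrical and installs acid-labile groups that come off in step 6.

Step 4
Reactants: 6 1-[4-methoxy-2,6-bis(methoxymethoxy)phenyl]ethan-1-one
Product: 8 2-diazo-1-[4-methoxy-2,6-bis(methoxymethoxy)phenyl]ethan-1-one, via trifluoroacetyl diketone 7 (not isolated)
Conditions: LiHMDS, THF, −78 °C, then CF3CO2CH2CF3; dilute HCl wash; then MsN3, Et3N, H2O (1 equiv), MeCN, rt
Reagents that add atoms: methanesulfonyl azide, CS(=O)(=O)N=[N+]=[N-]; 2,2,2-trifluoroethyl trifluoroacetate, O=C(OCC(F)(F)F)C(F)(F)F (its CF3CO group appears only in 7)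
Why: Detrifluoroacetylative diazo transfer (Danheiser procedure), in which Claisen trifluoroacetylation of the lithium enolate activates the methyl ketone for Regitz diazo transfer and the adduct collapses with loss of the trifluoroacetyl group to the α-diazo ketone.

Step 5
Reactants: 4 (2S)-4-oxo-2-(prop-1-en-2-yl)chroman-7-yl pivalate; 8 2-diazo-1-[4-methoxy-2,6-bis(methoxymethoxy)phenyl]ethan-1-one
Product: 9 (2S)-4-[4-methoxy-2,6-bis(methoxymethoxy)benzoyl]-5-oxo-2-(prop-1-en-2-yl)-2,3,4,5-tetrahydro-1-benzoxepin-8-yl pivalate (C4 epimers)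
Conditions: BF3·OEt2 (1.5 equiv), CH2Cl2, −78 → −20 °C, slow addition of 8; aq. NaHCO3 quench
Reagents that add atoms: none
Why: BF3 activates the C4 carbonyl of 4, the nucleophilic diazo carbon of 8 adds to it, and in the resulting diazonium betaine the C3 methylene migrates from C4 to the diazonium carbon with loss of N2, so that the chromanone ring is enlarged by one carbon to a 1-benzoxepin-5-one whose new C4 already bears the A-ring acyl group (Tiffeneau–Demjanov-type Büchner–Curtius–Schlotterbeck homologation, the closest known case being the Lewis-acid-promoted ring expansion of chroman-4-ones and 1-tetralones with α-diazo esters). No ring is closed by cyclisation: the seven-membered ring arises from the six-membered one by a 1,2-shift of carbon, and the ring oxygen, C2 and the benzo carbons are carried over unchanged. The only new stereocentre (C4, between two carbonyls) is formed without control and does not matter because it is enolisable and becomes sp2 in step 6, while the C2 stereocentre is remote from the reacting atoms and no base is present that could open the β-aryloxy ketone. The step needs CH2 migration in preference to aryl migration, which is the usual outcome for acceptor-substituted diazo nucleophiles with aryl alkyl ketones and is supported here because CH2 migration keeps the aryl–C=O conjugation and the aryl group is deactivated by the para pivaloyloxy group; the acyl group on the diazonium carbon disfavours epoxide formation. Low temperature and slow addition of 8 to the preformed ketone–BF3 complex should keep the MOM ethers, the allylic aryl ether and the diazo ketone intact.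

Step 6
Reactants: 9 (2S)-4-[4-methoxy-2,6-bis(methoxymethoxy)benzoyl]-5-oxo-2-(prop-1-en-2-yl)-2,3,4,5-tetrahydro-1-benzoxepin-8-yl pivalate (C4 epimers)
Product: 11 isopropenyl oxepinoflavone: (2''S)-5-hydroxy-7-methoxy-4'-pivaloyloxyflavone bridged from C3 to O-2' by CH2–CH(isopropenyl), via bis-phenol diketone 10 (not isolated)
Conditions: TsOH·H2O (0.5 equiv), MeOH, 55 °C
Reagents that add atoms: none
Why: Acid-catalysed methanolysis of both MOM acetals is followed by 6-exo-trig hemiketalisation of one of the two equivalent phenols onto the benzoxepinone carbonyl and dehydration, the classical cyclodehydration of an o-hydroxyaryl 1,3-diketone to a flavone, with C2'' not involved.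

Step 7
Reactants: 11 isopropenyl oxepinoflavone
Product: 12 triethylsilyl peroxide: the flavone of 11 with C(CH3)2–OO–SiEt3 on C2'' in place of isopropenyl (2''S)
Conditions: Co(thd)2 (10 mol%), O2 (1 atm), Et3SiH (3 equiv), DCE, rt
Reagents that add atoms: dioxygen, O=O; triethylsilane, CC[SiH](CC)CC
Why: Isayama–Mukaiyama silylperoxidation, in which cobalt hydride transfers a hydrogen atom to the only reactive alkene to give the tertiary (Markovnikov) radical that is trapped by O2 and silylated, the tetrasubstituted electron-poor chromone C2=C3 bond and the C2'' stereocentre being left untouched.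

Step 8
Reactants: 12 triethylsilyl peroxide
Product: 14 peroxyketal: the flavone of 11 with C(CH3)2–OO–C(CH3)2OCH3 on C2'' (2''S), via free hydroperoxide 13 (not isolated)
Conditions: HCl (cat.), MeOH, 0 °C; NaHCO3, concentrate; then 2-methoxypropene, PPTS (cat.), CH2Cl2, 0 °C
Reagents that add atoms: 2-methoxypropene, COC(C)=C
Why: Methanolysis of the O–Si bond and acid-catalysed addition of the hydroperoxide to the enol ether give a 2-methoxyprop-2-yl peroxyketal, a base-stable dialkyl-type peroxide, the chelated 5-OH being inert to the enol ether.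

Step 9
Reactants: 14 peroxyketal
Product: 15 6-iodo peroxyketal: compound 14 with iodine at C6
Conditions: NIS (1.05 equiv), DMF, 0 °C → rt, dark
Reagents that add atoms: N-iodosuccinimide, O=C1CCC(=O)N1I
Why: Electrophilic aromatic iodination at C6, the only position ortho to the free 5-OH and also flanked by 7-OMe, in line with the ortho-to-phenol selectivity of 5-hydroxy-7-alkoxyflavones and 2-hydroxy-4,6-dialkoxyacetophenones, while the 4'-pivalate deactivates the B ring and the neutral medium spares the peroxyketal.

Step 10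
Reactants: 16 3-methylbut-1-yne; 17 pinacolborane
Product: 18 (E)-2-(3-methylbut-1-en-1-yl)-4,4,5,5-tetramethyl-1,3,2-dioxaborolane
Conditions: Cp2Zr(H)Cl (5 mol%), Et3N (10 mol%), neat, 60 °C, sealed tube
Reagents that add atoms: none
Why: Zirconocene-catalysed syn-hydroboration of the terminal alkyne places boron on the terminal carbon and should give the (E)-alkenylboronate only.

Step 11
Reactants: 15 6-iodo peroxyketal; 18 (E)-2-(3-methylbut-1-en-1-yl)-4,4,5,5-tetramethyl-1,3,2-dioxaborolane
Product: 20 4'-phenol peroxyketal: (2''S)-5,4'-dihydroxy-7-methoxy-6-[(E)-3-methylbut-1-enyl]flavone bridged from C3 to O-2' by CH2–CH[C(CH3)2OOC(CH3)2OCH3], via coupled pivalate 19 (not isolated)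
Conditions: Pd(dppf)Cl2 (5 mol%), K2CO3 (3 equiv), dioxane/H2O 5:1, 70 °C; then MeOH, K2CO3, 40 °C
Reagents that add atoms: none
Why: Suzuki–Miyaura coupling with retention of the (E)-geometry, the hydroperoxide being masked as a base-stable peroxyketal of the kind that tolerates Pd(0) cross-coupling (as 1,2,4-trioxanes do), after which carbonate methanolysis removes the aryl pivalate while the O–O–H group is still protected.

Step 12
Reactants: 20 4'-phenol peroxyketal
Product: 21 target: (2''S)-5,4'-dihydroxy-7-methoxy-6-[(E)-3-methylbut-1-enyl]flavone bridged from C3 to O-2' by CH2–CH[C(CH3)2OOH]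
Conditions: AcOH/THF/H2O 3:1:1, rt
Reagents that add atoms: none
Why: Mild aqueous-acid hydrolysis of the 2-methoxyprop-2-yl peroxyketal should release the tertiary hydroperoxide under conditions too weak to protonate the electron-rich styrene, with C2'' untouched.

Compound list
1 | 7-hydroxy-4H-chromen-4-one | O=c1ccoc2cc(O)ccc12 | starting material
2 | 4-oxo-4H-chromen-7-yl pivalate | O=c1ccoc2cc(OC(=O)C(C)(C)C)ccc12 | intermediate
3 | isopropenylboronic acid pinacol ester | CC(=C)B1OC(C)(C)C(C)(C)O1 | starting material
4 | (2S)-4-oxo-2-(prop-1-en-2-yl)chroman-7-yl pivalate | O=C1C[C@@H](C(C)=C)Oc2cc(OC(=O)C(C)(C)C)ccc12 | intermediate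
5 | 1-(2,6-dihydroxy-4-methoxyphenyl)ethan-1-one | CC(=O)c1c(O)cc(OC)cc1O | starting material
6 | 1-[4-methoxy-2,6-bis(methoxymethoxy)phenyl]ethan-1-one | CC(=O)c1c(OCOC)cc(OC)cc1OCOC | intermediate
7 | 4,4,4-trifluoro-1-[4-methoxy-2,6-bis(methoxymethoxy)phenyl]butane-1,3-dione (not isolated) | O=C(CC(=O)C(F)(F)F)c1c(OCOC)cc(OC)cc1OCOC | intermediate
8 | 2-diazo-1-[4-methoxy-2,6-bis(methoxymethoxy)phenyl]ethan-1-one | [N-]=[N+]=CC(=O)c1c(OCOC)cc(OC)cc1OCOC | intermediate
9 | (2S)-4-[4-methoxy-2,6-bis(methoxymethoxy)benzoyl]-5-oxo-2-(prop-1-en-2-yl)-2,3,4,5-tetrahydro-1-benzoxepin-8-yl pivalate (C4 epimers, partly enolised) | O=C1C(C(=O)c2c(OCOC)cc(OC)cc2OCOC)C[C@@H](C(C)=C)Oc2cc(OC(=O)C(C)(C)C)ccc12 | intermediate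
10 | (2S)-4-(2,6-dihydroxy-4-methoxybenzoyl)-5-oxo-2-(prop-1-en-2-yl)-2,3,4,5-tetrahydro-1-benzoxepin-8-yl pivalate (not isolated) | O=C1C(C(=O)c2c(O)cc(OC)cc2O)C[C@@H](C(C)=C)Oc2cc(OC(=O)C(C)(C)C)ccc12 | intermediate
11 | isopropenyl oxepinoflavone: (2''S)-5-hydroxy-7-methoxy-4'-pivaloyloxyflavone bridged from C3 to O-2' by CH2–CH(isopropenyl) | COc1cc2oc3c(c(=O)c2c(O)c1)C[C@@H](C(C)=C)Oc1cc(OC(=O)C(C)(C)C)ccc1-3 | intermediate
12 | triethylsilyl peroxide: as 11 with C(CH3)2OOSiEt3 on C2'' (2''S) | COc1cc2oc3c(c(=O)c2c(O)c1)C[C@@H](C(C)(C)OO[Si](CC)(CC)CC)Oc1cc(OC(=O)C(C)(C)C)ccc1-3 | intermediate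
13 | free hydroperoxide: as 11 with C(CH3)2OOH on C2'' (2''S) (not isolated) | COc1cc2oc3c(c(=O)c2c(O)c1)C[C@@H](C(C)(C)OO)Oc1cc(OC(=O)C(C)(C)C)ccc1-3 | intermediate
14 | peroxyketal: as 11 with C(CH3)2OOC(CH3)2OCH3 on C2'' (2''S) | COc1cc2oc3c(c(=O)c2c(O)c1)C[C@@H](C(C)(C)OOC(C)(C)OC)Oc1cc(OC(=O)C(C)(C)C)ccc1-3 | intermediate
15 | 6-iodo peroxyketal: 14 with iodine at C6 | COc1cc2oc3c(c(=O)c2c(O)c1I)C[C@@H](C(C)(C)OOC(C)(C)OC)Oc1cc(OC(=O)C(C)(C)C)ccc1-3 | intermediate
16 | 3-methylbut-1-yne | CC(C)C#C | starting material
17 | pinacolborane | CC1(C)OBOC1(C)C | starting material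
18 | (E)-2-(3-methylbut-1-en-1-yl)-4,4,5,5-tetramethyl-1,3,2-dioxaborolane | CC(C)/C=C/B1OC(C)(C)C(C)(C)O1 | intermediate
19 | coupled pivalate: 14 with (E)-3-methylbut-1-enyl at C6 (not isolated) | COc1cc2oc3c(c(=O)c2c(O)c1/C=C/C(C)C)C[C@@H](C(C)(C)OOC(C)(C)OC)Oc1cc(OC(=O)C(C)(C)C)ccc1-3 | intermediate
20 | 4'-phenol peroxyketal: 19 without the pivaloyl group | COc1cc2oc3c(c(=O)c2c(O)c1/C=C/C(C)C)C[C@@H](C(C)(C)OOC(C)(C)OC)Oc1cc(O)ccc1-3 | intermediate
21 | target CNP0171472.1, (2''S)-hydroperoxide | COc1cc2oc3c(c(=O)c2c(O)c1/C=C/C(C)C)C[C@@H](C(C)(C)OO)Oc1cc(O)ccc1-3 | target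

Total step count: 12. Longest linear sequence: 9 steps (1, 2, 5, 6, 7, 8, 9, 11, 12; the diazo ketone branch via steps 3 and 4 is equally long).

Steps most likely to fail

Step 5. The aryl group may migrate in competition with the methylene, giving the isomeric ring-expanded ketone. The acceptor diazo ketone may also add too slowly to a doubly oxygen-deactivated aryl ketone, or the Lewis acid may cleave the MOM ethers or hold the product as a BF2 chelate. Fallback, setting out from 4 and returning at 9: the same one-carbon ring enlargement is run with the ester nucleophile that is documented for chroman-4-ones. Ethyl diazoacetate and BF3·OEt2 should give ethyl (2S)-5-oxo-8-(pivaloyloxy)-2-(prop-1-en-2-yl)-2,3,4,5-tetrahydro-1-benzoxepine-4-carboxylate F1. Krapcho dealkoxycarbonylation (LiCl, wet DMSO, 120 °C) gives (2S)-5-oxo-2-(prop-1-en-2-yl)-2,3,4,5-tetrahydro-1-benzoxepin-8-yl pivalate F2. The lithium enolate of F2 (LiHMDS, THF, −78 °C) is C-acylated with 1-[4-methoxy-2,6-bis(methoxymethoxy)benzoyl]-1H-benzotriazole F5 to give 9. The acyl donor comes from 5-methoxyresorcinol: MOM protection gives 1-methoxy-3,5-bis(methoxymethoxy)benzene F3, lithiation between the two MOM ethers and carboxylation give 4-methoxy-2,6-bis(methoxymethoxy)benzoic acid F4, and 1-(methylsulfonyl)benzotriazole/Et3N converts it into F5.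

Step 11. The O–O bond may be cleaved reductively by Pd(0)/phosphine, or oxidative addition at the doubly ortho-substituted, electron-rich C6–I bond may be so slow that protodeiodination takes over. Fallback, setting out from 14 and returning at 19 (the methanolysis stage of step 11); it is palladium-free and also bypasses step 9. Magnesium-mediated ortho-formylation (MgCl2, Et3N, paraformaldehyde, MeCN, reflux; Casnati–Skattebøl), possible only at C6 next to the free 5-OH, gives the 6-formyl peroxyketal F6. Julia–Kocienski olefination (KHMDS, THF, −78 °C) with 5-(isobutylsulfonyl)-1-phenyl-1H-tetrazole F8 then gives the (E)-alkene 19. F8 is made from 1-phenyl-1H-tetrazole-5-thiol and 1-bromo-2-methylpropane via 5-(isobutylsulfanyl)-1-phenyl-1H-tetrazole F7, followed by oxidation with H2O2/ammonium molybdate.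

Step 2. Facial selectivity of the alkenyl transfer may be insufficient, the chromone may be too unreactive towards the alkenyl-rhodium species, or the product may partly racemise by retro-oxa-Michael ring opening. Fallback, setting out from 2 and returning at 4: copper-catalysed conjugate addition of isopropenylmagnesium bromide (CuI, TMSCl, THF, −78 °C) gives racemic 4-oxo-2-(prop-1-en-2-yl)chroman-7-yl pivalate F9, which is resolved by preparative chromatography on a chiral stationary phase; the (S)-enantiomer is 4.

Further compounds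
F1 | step 5 | ethyl (2S)-5-oxo-8-(pivaloyloxy)-2-(prop-1-en-2-yl)-2,3,4,5-tetrahydro-1-benzoxepine-4-carboxylate | CCOC(=O)C1C[C@@H](C(C)=C)Oc2cc(OC(=O)C(C)(C)C)ccc2C1=O
F2 | step 5 | (2S)-5-oxo-2-(prop-1-en-2-yl)-2,3,4,5-tetrahydro-1-benzoxepin-8-yl pivalate | O=C1CC[C@@H](C(C)=C)Oc2cc(OC(=O)C(C)(C)C)ccc12
F3 | step 5 | 1-methoxy-3,5-bis(methoxymethoxy)benzene | COCOc1cc(OC)cc(OCOC)c1
F4 | step 5 | 4-methoxy-2,6-bis(methoxymethoxy)benzoic acid | COCOc1cc(OC)cc(OCOC)c1C(=O)O
F5 | step 5 | 1-[4-methoxy-2,6-bis(methoxymethoxy)benzoyl]-1H-benzotriazole | COCOc1cc(OC)cc(OCOC)c1C(=O)n1nnc2ccccc12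
F6 | step 11 | 6-formyl peroxyketal: 14 with CHO at C6 | COc1cc2oc3c(c(=O)c2c(O)c1C=O)C[C@@H](C(C)(C)OOC(C)(C)OC)Oc1cc(OC(=O)C(C)(C)C)ccc1-3
F7 | step 11 | 5-(isobutylsulfanyl)-1-phenyl-1H-tetrazole | CC(C)CSc1nnnn1-c1ccccc1
F8 | step 11 | 5-(isobutylsulfonyl)-1-phenyl-1H-tetrazole | CC(C)CS(=O)(=O)c1nnnn1-c1ccccc1
F9 | step 2 | racemic 4-oxo-2-(prop-1-en-2-yl)chroman-7-yl pivalate | O=C1CC(C(C)=C)Oc2cc(OC(=O)C(C)(C)C)ccc12
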